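The route rests on cutting C1–C15 and C13–C14, the two bonds of the cyclohexene (C1, C14, C13, C12, C11, C15). That ring holds the tetrasubstituted butenolide alkene C11=C12 at a bridgehead of the bicyclo[9.3.1] core, which is the mark of a type 2 intramolecular Diels–Alder reaction. One cycloaddition closes the cyclohexene and the 12-membered ring (C1 to C11 plus C15) and sets C1. Its precursor 21 is an (R)-3-methylidene-4-isopropylidene butyrolactone whose C10 carries a nine-atom chain with the (E)-C7=C8 alkene, the C6 acetate, the C4 exo-methylene and a terminal vinyl ketone (C2 ketone, C1=C14).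

Key step: step 14

Remarks on the chemistry:
- Locants C1–C20 are those of the target skeleton: C1 bridgehead CH; C2, C3 CH2; C4 with C20H2; C5 CH2; C6 CHOAc; C7=C8 with C19 methyl on C8; C9 CH2; C10 lactone CH–O; C11=C12; C13, C14 CH2; C15 CMe2; C18 lactone C=O.
- The diene lactone is built by Sonogashira coupling and cyclocarbonylation. An Alder-ene closure of a propiolate onto a prenyl-type alkene would be expected to give the isopropenyl 1,4-diene, not the conjugated isopropylidene diene.
- The C6 oxygen is carried as its acetate from step 11, so no silyl exchange is needed at the end.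
- The C2 carbinol centre in 20, 23 and 24 is formed without control and later removed; it is drawn without configuration.

Step 1
Reactants: 1 3-methylbut-2-enal (prenal)
Product: 3 2-bromo-3-methylbut-2-enal, via 2,3-dibromo-3-methylbutanal 2 (not isolated)
Conditions: Br2, CH2Cl2, −10 °C; then Et3N, 0 °C → rt
Reagents that add atoms: bromine, BrBr
Why: Bromination–dehydrobromination: bromine adds across the enal alkene and triethylamine removes HBr through the acidic α-hydrogen, giving the α-bromo enal with no stereocentre involved.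

Step 2
Reactants: 3 2-bromo-3-methylbut-2-enal; 4 ethynyl(trimethyl)silane
Product: 5 3-methyl-2-[(trimethylsilyl)ethynyl]but-2-enal
Conditions: PdCl2(PPh3)2 (3 mol %), CuI (5 mol %), Et3N, THF, rt
Reagents that add atoms: none
Why: Sonogashira coupling: the C–Br bond of the α-bromo enal is activated for oxidative addition and couples with the copper acetylide while the aldehyde is untouched.

Step 3
Reactants: 6 methyl 3-methylbut-2-enoate
Product: 8 tert-butyl[(1-methoxy-3-methylbuta-1,3-dien-1-yl)oxy]dimethylsilane, via lithium 1-methoxy-3-methylbuta-1,3-dien-1-olate 7 (not isolated)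
Conditions: LDA, THF, −78 °C; then TBSCl, DMPU, −78 °C → rt
Reagents that add atoms: tert-butyldimethylsilyl chloride, CC(C)(C)[Si](C)(C)Cl
Why: γ-Deprotonation of the senecioate gives the lithium dienolate, which is silylated on oxygen (silyl ketene acetal formation); the ketene acetal geometry is of no consequence.

Step 4
Reactants: 5 3-methyl-2-[(trimethylsilyl)ethynyl]but-2-enal; 8 tert-butyl[(1-methoxy-3-methylbuta-1,3-dien-1-yl)oxy]dimethylsilane
Product: 9 methyl (2E,5R)-5-hydroxy-3-methyl-6-(propan-2-ylidene)-8-(trimethylsilyl)oct-2-en-7-ynoate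
Conditions: SiCl4, Denmark binaphthyldiamine bisphosphoramide (5 mol %), iPr2NEt (cat.), CH2Cl2, −78 °C; aq. KF/NaHCO3
Reagents that add atoms: none
Why: Denmark vinylogous Mukaiyama aldol reaction: the phosphoramide-bound trichlorosilyl cation activates the aldehyde, the dienolate reacts through its γ-carbon to give the (E)-enoate (C7=C8), and the catalyst antipode is chosen for Re-face attack so that C10 is set as R, to be checked by Mosher ester analysis.

Step 5
Reactants: 9 methyl (2E,5R)-5-hydroxy-3-methyl-6-(propan-2-ylidene)-8-(trimethylsilyl)oct-2-en-7-ynoate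
Product: 10 (2E,5R)-3-methyl-6-(propan-2-ylidene)-8-(trimethylsilyl)oct-2-en-7-yne-1,5-diol
Conditions: DIBAL-H (3.3 equiv), CH2Cl2, −78 °C; Rochelle salt
Reagents that add atoms: none
Why: DIBAL-H reduces the conjugated ester in a 1,2-sense to the allylic alcohol at low temperature and leaves the silylalkyne, the alkenes and C10 alone.

Step 6
Reactants: 10 (2E,5R)-3-methyl-6-(propan-2-ylidene)-8-(trimethylsilyl)oct-2-en-7-yne-1,5-diol
Product: 11 (2E,5R)-3-methyl-6-(propan-2-ylidene)oct-2-en-7-yne-1,5-diol
Conditions: K2CO3 (cat.), MeOH, rt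
Reagents that add atoms: none
Why: Carbonate-catalysed methanolysis of the alkynyl C–Si bond (protodesilylation) frees the terminal alkyne under conditions that touch nothing else.

Step 7
Reactants: 11 (2E,5R)-3-methyl-6-(propan-2-ylidene)oct-2-en-7-yne-1,5-diol
Product: 12 (2E,5R)-5-hydroxy-3-methyl-6-(propan-2-ylidene)oct-2-en-7-ynal
Conditions: TEMPO (10 mol %), PhI(OAc)2, CH2Cl2, rt
Reagents that add atoms: none
Why: TEMPO/PhI(OAc)2 oxidation: the oxoammonium ion oxidises the unhindered primary allylic alcohol much faster than the hindered secondary C10 carbinol and keeps the (E)-geometry.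

Step 8
Reactants: 12 (2E,5R)-5-hydroxy-3-methyl-6-(propan-2-ylidene)oct-2-en-7-ynal; 13 carbon monoxide
Product: 14 (2E)-3-methyl-4-[(2R)-4-methylidene-5-oxo-3-(propan-2-ylidene)oxolan-2-yl]but-2-enal
Conditions: PdCl2 (5 mol %), PPh3 (10 mol %), SnCl2 (5 mol %), CO (7 bar), MeCN, 65 °C
Reagents that add atoms: none
Why: Norton-type palladium-catalysed cyclocarbonylation of a homopropargylic alcohol: the alkoxycarbonyl–palladium species formed at the C10 oxygen adds syn across the alkyne in a 5-exo sense and protonolysis releases the α-methylene lactone, so the s-cis diene C15=C11–C12=C13 arises with C10 untouched.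

Step 9
Reactants: 15 3-chloro-2-(chloromethyl)prop-1-ene
Product: 16 tributyl[2-(chloromethyl)prop-2-en-1-yl]stannane
Conditions: Bu3SnLi (from Bu3SnH, LDA, THF, 0 °C) added to 15 (3 equiv), THF, −78 °C
Reagents that add atoms: tributylstannyllithium, [Li+].CCCC[Sn-](CCCC)CCCC
Why: SN2 displacement of one allylic chloride by the stannyl anion; excess dichloride and inverse addition limit double substitution.

Step 10
Reactants: 14 (2E)-3-methyl-4-[(2R)-4-methylidene-5-oxo-3-(propan-2-ylidene)oxolan-2-yl]but-2-enal; 16 tributyl[2-(chloromethyl)prop-2-en-1-yl]stannane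
Product: 17 (5R)-5-[(2E,4S)-6-(chloromethyl)-4-hydroxy-2-methylhepta-2,6-dien-1-yl]-3-methylidene-4-(propan-2-ylidene)oxolan-2-one
Conditions: (S)-BINOL (20 mol %), Ti(OiPr)4 (10 mol %), 4 Å MS, CH2Cl2, −20 °C; aq. NaHCO3
Reagents that add atoms: none
Why: Keck asymmetric allylation: the BINOL–titanium Lewis acid activates the enal and the allylstannane adds 1,2 in an SE2′ sense to the Si face under catalyst control, setting C6 as S, while the α-methylene lactone is not an acceptor for allylstannanes.

Step 11
Reactants: 17 (5R)-5-[(2E,4S)-6-(chloromethyl)-4-hydroxy-2-methylhepta-2,6-dien-1-yl]-3-methylidene-4-(propan-2-ylidene)oxolan-2-one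
Product: 18 (2E,4S)-6-(chloromethyl)-2-methyl-1-[(2R)-4-methylidene-5-oxo-3-(propan-2-ylidene)oxolan-2-yl]hepta-2,6-dien-4-yl acetate
Conditions: Ac2O, Et3N, DMAP (cat.), CH2Cl2, 0 °C
Reagents that add atoms: acetic anhydride, CC(=O)OC(C)=O
Why: DMAP-catalysed acetylation of the secondary allylic alcohol, run cold and briefly so that the allylic chloride is not displaced; this installs the acetate of the target.

Step 12
Reactants: 18 (2E,4S)-6-(chloromethyl)-2-methyl-1-[(2R)-4-methylidene-5-oxo-3-(propan-2-ylidene)oxolan-2-yl]hepta-2,6-dien-4-yl acetate; 19 prop-2-enal (acrolein)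
Product: 20 (2E,4S)-8-hydroxy-2-methyl-6-methylidene-1-[(2R)-4-methylidene-5-oxo-3-(propan-2-ylidene)oxolan-2-yl]deca-2,9-dien-4-yl acetate (both C8 epimers, C2 of the target numbering)
Conditions: In powder, NaI (cat.), acrolein (3 equiv), DMF, rt; aq. NH4Cl
Reagents that add atoms: none
Why: Indium-mediated Barbier allylation: the allylindium species formed in situ adds 1,2 to acrolein and ignores the acetate, the lactone and the conjugated alkenes, and the symmetric 2-substituted allyl unit makes the SE2′ regiochemistry irrelevant.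

Step 13
Reactants: 20 (2E,4S)-8-hydroxy-2-methyl-6-methylidene-1-[(2R)-4-methylidene-5-oxo-3-(propan-2-ylidene)oxolan-2-yl]deca-2,9-dien-4-yl acetate
Product: 21 (2E,4S)-2-methyl-6-methylidene-1-[(2R)-4-methylidene-5-oxo-3-(propan-2-ylidene)oxolan-2-yl]-8-oxodeca-2,9-dien-4-yl acetate
Conditions: Dess–Martin periodinane, NaHCO3, CH2Cl2, 0 °C; used at once
Reagents that add atoms: none
Why: Dess–Martin oxidation under bicarbonate buffer should give the vinyl ketone without moving the β,γ-alkene C4=C20 into conjugation.

Step 14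
Reactants: 21 (2E,4S)-2-methyl-6-methylidene-1-[(2R)-4-methylidene-5-oxo-3-(propan-2-ylidene)oxolan-2-yl]-8-oxodeca-2,9-dien-4-yl acetate
Product: 22 (1R,6S,7E,10R)-6-acetoxy-2-oxoverticilla-4(20),7,11-trien-18,10-olide (the 2-oxo derivative of the target; C2 and C9 cis on the cyclohexene)
Conditions: PhMe (1 mM), BHT (cat.), degassed, base-washed glass, 100 °C
Reagents that add atoms: none
Why: A thermal, concerted but asynchronous normal-demand [4+2] cycloaddition of the lactone-locked s-cis diene C15=C11–C12=C13 with the vinyl ketone C1=C14; the closest known reaction types are type 2 intramolecular Diels–Alder reactions that give bridgehead alkenes, Diels–Alder macrocyclisations, and additions of dienes with a dimethylated terminus that join the dienophile α-carbon to that terminus. The cyclohexene (C1, C14, C13, C12, C11, C15) closes by the cycloaddition itself, and the 12-membered ring (C1 to C11 plus C15) closes through the same C1–C15 bond in the 1,3-bridged type 2 mode, leaving C11=C12 as the bridgehead butenolide alkene. The only new stereocentre, C1, is controlled by C10: the chain leaves C10 on one face of the planar diene lactone and should reach only that face, so C2 and C9 end up cis on the new ring (1R), and C1 is α to the ketone and could be equilibrated if needed. The step needs C1-to-C15 regiochemistry, which is secured electronically, because the two methyl groups make C13 the nucleophilic terminus that bonds to the enone β-carbon C14, and geometrically by the 1,3-bridging preference of the tether. High dilution suppresses dimerisation and the moderate temperature keeps the [1,5]-hydrogen shift of the diene slow.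

Step 15
Reactants: 22 (1R,6S,7E,10R)-6-acetoxy-2-oxoverticilla-4(20),7,11-trien-18,10-olide
Product: 23 (1R,6S,7E,10R)-6-acetoxy-2-hydroxyverticilla-4(20),7,11-trien-18,10-olide (C2 epimers)
Conditions: NaBH4, CeCl3·7H2O, MeOH, −40 °C
Reagents that add atoms: none
Why: Luche reduction: borohydride with CeCl3 reduces the saturated ketone at low temperature while the tetrasubstituted butenolide and the acetate are left; the C2 configuration is immaterial.

Step 16
Reactants: 23 (1R,6S,7E,10R)-6-acetoxy-2-hydroxyverticilla-4(20),7,11-trien-18,10-olide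
Product: 24 (1R,6S,7E,10R)-6-acetoxy-2-[(phenoxycarbonothioyl)oxy]verticilla-4(20),7,11-trien-18,10-olide
Conditions: PhOC(S)Cl, pyridine, DMAP (cat.), CH2Cl2, 0 °C → rt
Reagents that add atoms: O-phenyl chlorothionoformate, S=C(Cl)Oc1ccccc1
Why: Acylation of the secondary alcohol to the phenyl thionocarbonate (the Robins substrate for Barton–McCombie deoxygenation) under weak amine base that should not epimerise C10.

Step 17
Reactants: 24 (1R,6S,7E,10R)-6-acetoxy-2-[(phenoxycarbonothioyl)oxy]verticilla-4(20),7,11-trien-18,10-olide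
Product: 25 (1R,6S,7E,10R)-6-acetoxyverticilla-4(20),7,11-trien-18,10-olide (CNP0289913.1)
Conditions: Bu3SnH (0.1 M), AIBN (cat.), PhMe, 90 °C
Reagents that add atoms: none
Why: Barton–McCombie deoxygenation: the stannyl radical adds to the thiocarbonyl, β-scission gives the secondary C2 radical, and hydrogen transfer from the stannane at this concentration should outrun homoallyl–cyclopropylcarbinyl rearrangement; no stereocentre is touched.

Compound list
1 | 3-methylbut-2-enal (prenal) | CC(C)=CC=O | starting material
2 | 2,3-dibromo-3-methylbutanal | CC(C)(Br)C(Br)C=O | intermediate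
3 | 2-bromo-3-methylbut-2-enal | CC(C)=C(Br)C=O | intermediate
4 | ethynyl(trimethyl)silane | C#C[Si](C)(C)C | starting material
5 | 3-methyl-2-[(trimethylsilyl)ethynyl]but-2-enal | CC(C)=C(C=O)C#C[Si](C)(C)C | intermediate
6 | methyl 3-methylbut-2-enoate | COC(=O)C=C(C)C | starting material
7 | lithium 1-methoxy-3-methylbuta-1,3-dien-1-olate | [Li+].C=C(C)C=C([O-])OC | intermediate
8 | tert-butyl[(1-methoxy-3-methylbuta-1,3-dien-1-yl)oxy]dimethylsilane | C=C(C)C=C(OC)O[Si](C)(C)C(C)(C)C | intermediate
9 | methyl (2E,5R)-5-hydroxy-3-methyl-6-(propan-2-ylidene)-8-(trimethylsilyl)oct-2-en-7-ynoate | COC(=O)/C=C(C)/C[C@@H](O)C(=C(C)C)C#C[Si](C)(C)C | intermediate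
10 | (2E,5R)-3-methyl-6-(propan-2-ylidene)-8-(trimethylsilyl)oct-2-en-7-yne-1,5-diol | OC/C=C(C)/C[C@@H](O)C(=C(C)C)C#C[Si](C)(C)C | intermediate
11 | (2E,5R)-3-methyl-6-(propan-2-ylidene)oct-2-en-7-yne-1,5-diol | OC/C=C(C)/C[C@@H](O)C(=C(C)C)C#C | intermediate
12 | (2E,5R)-5-hydroxy-3-methyl-6-(propan-2-ylidene)oct-2-en-7-ynal | O=C/C=C(C)/C[C@@H](O)C(=C(C)C)C#C | intermediate
13 | carbon monoxide | [C-]#[O+] | starting material
14 | (2E)-3-methyl-4-[(2R)-4-methylidene-5-oxo-3-(propan-2-ylidene)oxolan-2-yl]but-2-enal | O=C/C=C(C)/C[C@H]1OC(=O)C(=C)C1=C(C)C | intermediate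
15 | 3-chloro-2-(chloromethyl)prop-1-ene | C=C(CCl)CCl | starting material
16 | tributyl[2-(chloromethyl)prop-2-en-1-yl]stannane | CCCC[Sn](CCCC)(CCCC)CC(=C)CCl | intermediate
17 | (5R)-5-[(2E,4S)-6-(chloromethyl)-4-hydroxy-2-methylhepta-2,6-dien-1-yl]-3-methylidene-4-(propan-2-ylidene)oxolan-2-one | ClCC(=C)C[C@H](O)/C=C(C)/C[C@H]1OC(=O)C(=C)C1=C(C)C | intermediate
18 | (2E,4S)-6-(chloromethyl)-2-methyl-1-[(2R)-4-methylidene-5-oxo-3-(propan-2-ylidene)oxolan-2-yl]hepta-2,6-dien-4-yl acetate | ClCC(=C)C[C@H](OC(C)=O)/C=C(C)/C[C@H]1OC(=O)C(=C)C1=C(C)C | intermediate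
19 | prop-2-enal (acrolein) | C=CC=O | starting material
20 | (2E,4S)-8-hydroxy-2-methyl-6-methylidene-1-[(2R)-4-methylidene-5-oxo-3-(propan-2-ylidene)oxolan-2-yl]deca-2,9-dien-4-yl acetate (C8 epimers) | C=CC(O)CC(=C)C[C@H](OC(C)=O)/C=C(C)/C[C@H]1OC(=O)C(=C)C1=C(C)C | intermediate
21 | (2E,4S)-2-methyl-6-methylidene-1-[(2R)-4-methylidene-5-oxo-3-(propan-2-ylidene)oxolan-2-yl]-8-oxodeca-2,9-dien-4-yl acetate (Diels–Alder precursor) | C=CC(=O)CC(=C)C[C@H](OC(C)=O)/C=C(C)/C[C@H]1OC(=O)C(=C)C1=C(C)C | intermediate
22 | (1R,6S,7E,10R)-6-acetoxy-2-oxoverticilla-4(20),7,11-trien-18,10-olide (Diels–Alder product) | C=C1CC(=O)[C@@H]2CCC3=C([C@@H](C/C(C)=C/[C@@H](OC(C)=O)C1)OC3=O)C2(C)C | intermediate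
23 | (1R,6S,7E,10R)-6-acetoxy-2-hydroxyverticilla-4(20),7,11-trien-18,10-olide (C2 epimers) | C=C1CC(O)[C@@H]2CCC3=C([C@@H](C/C(C)=C/[C@@H](OC(C)=O)C1)OC3=O)C2(C)C | intermediate
24 | (1R,6S,7E,10R)-6-acetoxy-2-[(phenoxycarbonothioyl)oxy]verticilla-4(20),7,11-trien-18,10-olide | C=C1CC(OC(=S)Oc4ccccc4)[C@@H]2CCC3=C([C@@H](C/C(C)=C/[C@@H](OC(C)=O)C1)OC3=O)C2(C)C | intermediate
25 | (1R,6S,7E,10R)-6-acetoxyverticilla-4(20),7,11-trien-18,10-olide (CNP0289913.1) | C=C1CC[C@@H]2CCC3=C([C@@H](C/C(C)=C/[C@@H](OC(C)=O)C1)OC3=O)C2(C)C | target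

Total step count: 17 (15 in the main line plus the two reagent preparations, steps 3 and 9).
Longest linear sequence: 15 steps (1, 2, 4–8, 10–17).

Steps most likely to fail

1. Step 14. Ring closure may be too slow at the dilution it needs. A [1,5]-hydrogen shift in the diene, oligomerisation, or closure in the 1,4-bridged sense could then take over, and face selection could be incomplete. The fallback uses known chemistry: it forms the cyclohexene first and closes the macrocycle afterwards. It sets out from 18. An intermolecular Diels–Alder reaction with acrolein 19 (excess, toluene, 60–80 °C) should join the dienophile α-carbon to the dimethylated terminus. The C1 epimers of the adduct are equilibrated with DBU, and the epimer wanted is (2E,4S)-6-(chloromethyl)-1-[(1R,6R)-6-formyl-7,7-dimethyl-3-oxo-1,3,4,5,6,7-hexahydro-2-benzofuran-1-yl]-2-methylhepta-2,6-dien-4-yl acetate F1. An intramolecular Nozaki–Hiyama allylation (CrCl2, cat. LiI, THF, high dilution) then adds the C3 allylchromium to the C2 aldehyde and closes the 12-membered ring. The route is rejoined at 23.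

2. Step 8. The allylic C10 hydroxyl may ionise or be substituted under the Pd/Sn conditions, or the enal may react, before the intramolecular alkoxycarbonylation takes place. The fallback makes the C11–C12 bond by cross-coupling and sets out from 3.
- The vinylogous aldol conditions of step 4, applied to 3 and 8, should give methyl (2E,5R)-6-bromo-5-hydroxy-3,7-dimethylocta-2,6-dienoate F2.
- DIBAL-H reduction gives (2E,5R)-6-bromo-3,7-dimethylocta-2,6-diene-1,5-diol F3.
- TEMPO/PhI(OAc)2 oxidation gives (2E,5R)-6-bromo-5-hydroxy-3,7-dimethylocta-2,6-dienal F4.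
- The coupling partner is methyl 2-(tributylstannyl)prop-2-enoate F5, made by Pd-catalysed hydrostannation of commercial methyl propiolate.
- Copper-assisted Stille coupling of F4 with F5 (Pd(PPh3)4, CuCl, LiCl, DMSO) would give methyl (4R,6E)-4-hydroxy-6-methyl-2-methylidene-8-oxo-3-(propan-2-ylidene)oct-6-enoate F6.
- F6 lactonises (PPTS if needed) and the route is rejoined at 14.

3. Step 4. The dienolate may attack through its α-carbon, or facial discrimination may be poor on the hindered, cross-conjugated 2-alkynyl enal. The fallback builds C7=C8 by carbometalation and sets out from 5. Asymmetric propargylation with allenylboronic acid pinacol ester under chiral phosphoric acid catalysis should give (4R)-5-(propan-2-ylidene)-7-(trimethylsilyl)hepta-1,6-diyn-4-ol F7. Negishi zirconium-catalysed carboalumination of its terminal alkyne (Me3Al, Cp2ZrCl2, CH2Cl2) and trapping of the alkenylalane with paraformaldehyde then gives the (E)-allylic alcohol. The route is rejoined at 10.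

Further compounds
F1 | step 14 | (2E,4S)-6-(chloromethyl)-1-[(1R,6R)-6-formyl-7,7-dimethyl-3-oxo-1,3,4,5,6,7-hexahydro-2-benzofuran-1-yl]-2-methylhepta-2,6-dien-4-yl acetate | ClCC(=C)C[C@H](OC(C)=O)/C=C(C)/C[C@H]1OC(=O)C2=C1C(C)(C)[C@H](C=O)CC2
F2 | step 8 | methyl (2E,5R)-6-bromo-5-hydroxy-3,7-dimethylocta-2,6-dienoate | COC(=O)/C=C(C)/C[C@@H](O)C(Br)=C(C)C
F3 | step 8 | (2E,5R)-6-bromo-3,7-dimethylocta-2,6-diene-1,5-diol | OC/C=C(C)/C[C@@H](O)C(Br)=C(C)C
F4 | step 8 | (2E,5R)-6-bromo-5-hydroxy-3,7-dimethylocta-2,6-dienal | O=C/C=C(C)/C[C@@H](O)C(Br)=C(C)C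
F5 | step 8 | methyl 2-(tributylstannyl)prop-2-enoate | C=C(C(=O)OC)[Sn](CCCC)(CCCC)CCCC
F6 | step 8 | methyl (4R,6E)-4-hydroxy-6-methyl-2-methylidene-8-oxo-3-(propan-2-ylidene)oct-6-enoate | C=C(C(=O)OC)C(=C(C)C)[C@H](O)C/C(C)=C/C=O
F7 | step 4 | (4R)-5-(propan-2-ylidene)-7-(trimethylsilyl)hepta-1,6-diyn-4-ol | C#CC[C@@H](O)C(=C(C)C)C#C[Si](C)(C)C
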